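## Retrosynthetic overview

1. Target ⇐ cross-metathesis of a terminal vinyl group with methyl vinyl ketone (last step, installs the E-enone).
2. C2–C3 bond ⇐ axial addition of the bis-silyl ketene acetal of acetic acid to a cyclic peroxycarbenium ion from a 3-methoxy-1,2-dioxane (sets C3 cis to the C4 ethyl group).
3. 1,2-Dioxane (the only ring, closed in step 9) ⇐ key step: a tertiary C6 radical, released by decarboxylation of a fully substituted carboxylic acid, captures O2 (C6–O bond); the hydroperoxide then closes onto a C3 acetal.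
4. Quaternary acid ⇐ two dianion alkylations of butanoic acid, with a west bromo acetal and an east iodide.
5. Both electrophiles ⇐ one chiral bromide from copper-catalysed SN2′ ethylation of (E)-1,4-dibromobut-2-ene (supplies C4 and C10); C8 comes from ethyl (S)-lactate by an inverting sp3–sp3 coupling.

Assumption: centres not yet fixed (C6 before the separation in step 11, the acetal carbon C3 in 18, the ring carbon of ozonide 3) carry no descriptor and stand for both epimers; C1–C14 number the main chain of the target (C1 = CO2H, C3 and C6 = the ring carbons bound to oxygen).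

## Route

Step 1
Reactants: 1 (E)-1,4-dibromobut-2-ene
Product: 2 (R)-3-(bromomethyl)pent-1-ene
Conditions: EtMgBr (1.2 equiv), CuBr·SMe2 (3 mol %), Taniaphos (3.5 mol %, the enantiomer that gives the R bromide), CH2Cl2, −75 °C
Reagents that add atoms: ethylmagnesium bromide, CC[Mg]Br
Why: Copper-catalysed asymmetric allylic alkylation (SN2′) with a Grignard reagent: the chiral diphosphine–copper complex delivers ethyl to the γ-carbon and so creates the ethyl-bearing stereocentre (R here, later both C4 and C10), while the remaining homoallylic bromide is inert.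

Step 2
Reactants: 2 (R)-3-(bromomethyl)pent-1-ene
Product: 5 (R)-2-(bromomethyl)-1,1-dimethoxybutane, via ozonide 3 (not isolated), via aldehyde 4 (not isolated)
Conditions: O3, CH2Cl2, −78 °C; Me2S, −78 → 0 °C; then MeOH, HC(OMe)3, TsOH·H2O (5 mol %), 0 °C → rt; NaHCO3
Reagents that add atoms: trimethyl orthoformate, COC(OC)OC
Why: Ozonolysis with reductive work-up followed in the same flask by acid-catalysed acetalisation traps the β-bromo aldehyde before it can lose HBr or epimerise, so the stereocentre from step 1 is carried through unchanged.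

Step 3
Reactants: 6 ethyl (S)-lactate
Product: 7 ethyl (S)-2-{[(trifluoromethyl)sulfonyl]oxy}propanoate
Conditions: Tf2O, 2,6-lutidine, CH2Cl2, −78 → 0 °C
Reagents that add atoms: trifluoromethanesulfonic anhydride, O=S(=O)(OS(=O)(=O)C(F)(F)F)C(F)(F)F
Why: O-Sulfonylation of a secondary alcohol touches only the O–H bond, so the lactate stereocentre is retained and becomes an excellent SN2 leaving group.

Step 4
Reactants: 2 (R)-3-(bromomethyl)pent-1-ene; 7 ethyl (S)-2-{[(trifluoromethyl)sulfonyl]oxy}propanoate
Product: 9 ethyl (2S,4S)-4-ethyl-2-methylhex-5-enoate, via Grignard reagent 8 (not isolated)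
Conditions: Mg, THF, 40 °C; 1,4-dioxane (MgBr2 precipitated); then 7, ZnCl2 (10 mol %), THF, 0 °C
Reagents that add atoms: none
Why: Zinc-catalysed stereospecific sp3–sp3 cross-coupling of an α-triflyloxy ester with an alkylmagnesium reagent: the triorganozincate displaces triflate by SN2 with inversion, which sets C8 (2S in 9) from (S)-lactate, and removing MgBr2 keeps bromide from eroding the ee by double inversion.

Step 5
Reactants: 9 ethyl (2S,4S)-4-ethyl-2-methylhex-5-enoate
Product: 10 (2S,4S)-4-ethyl-2-methylhex-5-en-1-ol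
Conditions: LiAlH4, Et2O, 0 °C
Reagents that add atoms: none
Why: Hydride reduction of the ester to the primary alcohol involves no stereocentre.

Step 6
Reactants: 10 (2S,4S)-4-ethyl-2-methylhex-5-en-1-ol
Product: 11 (3S,5S)-3-ethyl-6-iodo-5-methylhex-1-ene
Conditions: I2, PPh3, imidazole, CH2Cl2, 0 °C → rt
Reagents that add atoms: iodine, II
Why: Appel-type iodination: iodide displaces the alkoxyphosphonium group at the primary carbon, remote from both stereocentres.

Step 7
Reactants: 12 butanoic acid; 5 (R)-2-(bromomethyl)-1,1-dimethoxybutane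
Product: 14 (4S)-4-(dimethoxymethyl)-2-ethylhexanoic acid (both C2 epimers), via dianion 13 (not isolated)
Conditions: LiN(iPr)2 (2.2 equiv), THF/DMPU, 0 °C → rt; then 5, 0 → 40 °C; cold dilute HCl to pH 4
Reagents that add atoms: none
Why: Alkylation of a carboxylic acid dianion (enediolate) by SN2 on the primary bromide gives the acid directly; the new α-centre (future C6) forms unselectively, which is irrelevant because it becomes a planar radical in step 9.

Step 8
Reactants: 14 (4S)-4-(dimethoxymethyl)-2-ethylhexanoic acid; 11 (3S,5S)-3-ethyl-6-iodo-5-methylhex-1-ene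
Product: 16 (4S,6S)-2-[(2S)-2-(dimethoxymethyl)butyl]-2,6-diethyl-4-methyloct-7-enoic acid (both C2 epimers), via dianion 15 (not isolated)
Conditions: LiN(iPr)2 (2.3 equiv), THF/DMPU, 0 → 45 °C; then 11, rt → 45 °C; cold dilute HCl to pH 4
Reagents that add atoms: none
Why: A second enediolate alkylation builds the fully substituted α-carbon (all three C6 substituents plus the carboxyl group that is expelled next); the strongly nucleophilic dianion with DMPU allows SN2 on the β-methyl-branched primary iodide, and the configuration of this centre again does not matter.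

Step 9
Reactants: 16 (4S,6S)-2-[(2S)-2-(dimethoxymethyl)butyl]-2,6-diethyl-4-methyloct-7-enoic acid
Product: 18 (4S)-4,6-diethyl-6-[(2S,4S)-4-ethyl-2-methylhex-5-en-1-yl]-3-methoxy-1,2-dioxane (C3/C6 epimer mixture), via hydroperoxide 17 (not isolated)
Conditions: 9-mesityl-10-methylacridinium tetrafluoroborate (5 mol %), 2,6-lutidine (20 mol %), O2 (1 atm), ClCH2CH2Cl, 450 nm LEDs, 20 °C; then camphorsulfonic acid (40 mol %), 4 Å molecular sieves, 0 °C → rt
Reagents that add atoms: dioxygen, O=O
Why: Proposed new method: the carboxylate of 16 is oxidised by the excited acridinium, the acyloxy radical loses CO2, the planar tertiary C6 radical captures O2 at near diffusion rate (this forms the C6–O bond without facial bias, so both C6 epimers arise about 1:1) and the peroxyl radical is reduced by the acridinyl radical and protonated to hydroperoxide 17, which acid then closes onto the dimethyl acetal by six-membered transacetalisation; the closest known reaction types are the photocatalytic aerobic decarboxylative hydroxylation of carboxylic acids (which passes through the same hydroperoxide) and the Barton decarboxylative hydroperoxidation.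

Step 10
Reactants: 19 trimethylsilyl acetate
Product: 21 1,1-bis(trimethylsilyloxy)ethene, via lithium enolate 20 (not isolated)
Conditions: LiN(iPr)2, THF, −78 °C; Me3SiCl, −78 °C → rt; filtration, distillation
Reagents that add atoms: chlorotrimethylsilane, C[Si](C)(C)Cl
Why: O-Silylation of the lithium enolate of a silyl ester gives the bis-silyl ketene acetal, an acetic acid enolate equivalent that releases the free acid on work-up.

Step 11
Reactants: 18 (4S)-4,6-diethyl-6-[(2S,4S)-4-ethyl-2-methylhex-5-en-1-yl]-3-methoxy-1,2-dioxane; 21 1,1-bis(trimethylsilyloxy)ethene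
Product: 23 2-[(3S,4S,6R)-4,6-diethyl-6-[(2S,4S)-4-ethyl-2-methylhex-5-en-1-yl]-1,2-dioxan-3-yl]acetic acid, via silyl ester 22 (not isolated)
Conditions: 21 (2.5 equiv), Me3SiOTf (0.5 equiv), CH2Cl2, −78 °C; pH 4 phosphate buffer; preparative HPLC (C6 epimers separated)
Reagents that add atoms: none
Why: Mukaiyama-type addition of a silyl ketene acetal to a cyclic peroxycarbenium ion (known for 3-alkoxy-1,2-dioxanes): Me3SiOTf ionises the methoxy group, the half-chair cation keeps the C4 ethyl group pseudo-equatorial and the nucleophile enters axially through a chair-like transition state, which places the acetic acid arm axial and cis to the C4 ethyl group (3S) in both C6 series; work-up hydrolyses the silyl ester and the wanted 6R epimer is separated from its 6S partner.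

Step 12
Reactants: 23 2-[(3S,4S,6R)-4,6-diethyl-6-[(2S,4S)-4-ethyl-2-methylhex-5-en-1-yl]-1,2-dioxan-3-yl]acetic acid; 24 methyl vinyl ketone
Product: 25 2-[(3S,4S,6R)-4,6-diethyl-6-[(2S,4S,5E)-4-ethyl-2-methyl-7-oxooct-5-en-1-yl]-1,2-dioxan-3-yl]acetic acid
Conditions: 24 (5 equiv), second-generation Hoveyda–Grubbs catalyst [RuCl2(H2IMes)(=CH–C6H4-2-OiPr)] (5 mol %), CH2Cl2, 40 °C
Reagents that add atoms: none
Why: Olefin cross-metathesis of a terminal alkene with an electron-poor partner is selective for the cross product and for the E enone, and the ruthenium carbene tolerates the dialkyl peroxide and the free acid; no stereocentre is touched.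

## Compound list

1 | (E)-1,4-dibromobut-2-ene | BrC/C=C/CBr | starting material
2 | (R)-3-(bromomethyl)pent-1-ene | CC[C@H](C=C)CBr | intermediate
3 | 3-[(2R)-1-bromobutan-2-yl]-1,2,4-trioxolane | CC[C@H](C1OCOO1)CBr | intermediate
4 | (R)-2-(bromomethyl)butanal | CC[C@H](C=O)CBr | intermediate
5 | (R)-2-(bromomethyl)-1,1-dimethoxybutane | CC[C@H](C(OC)OC)CBr | intermediate
6 | ethyl (S)-lactate | C[C@H](O)C(=O)OCC | starting material
7 | ethyl (S)-2-{[(trifluoromethyl)sulfonyl]oxy}propanoate | C[C@H](OS(=O)(=O)C(F)(F)F)C(=O)OCC | intermediate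
8 | [(2R)-2-ethylbut-3-en-1-yl]magnesium bromide | CC[C@H](C=C)C[Mg]Br | intermediate
9 | ethyl (2S,4S)-4-ethyl-2-methylhex-5-enoate | CC[C@H](C=C)C[C@H](C)C(=O)OCC | intermediate
10 | (2S,4S)-4-ethyl-2-methylhex-5-en-1-ol | CC[C@H](C=C)C[C@H](C)CO | intermediate
11 | (3S,5S)-3-ethyl-6-iodo-5-methylhex-1-ene | CC[C@H](C=C)C[C@H](C)CI | intermediate
12 | butanoic acid | CCCC(=O)O | starting material
13 | dilithium but-1-ene-1,1-bis(olate) (dianion of 12) | CCC=C([O-])[O-].[Li+].[Li+] | intermediate
14 | (4S)-4-(dimethoxymethyl)-2-ethylhexanoic acid (both C2 epimers) | CCC(C[C@H](CC)C(OC)OC)C(=O)O | intermediate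
15 | dilithium (4S)-4-(dimethoxymethyl)-2-ethylhex-1-ene-1,1-bis(olate) (dianion of 14) | CCC(C[C@H](CC)C(OC)OC)=C([O-])[O-].[Li+].[Li+] | intermediate
16 | (4S,6S)-2-[(2S)-2-(dimethoxymethyl)butyl]-2,6-diethyl-4-methyloct-7-enoic acid (both C2 epimers) | CC[C@H](C=C)C[C@H](C)CC(CC)(C[C@H](CC)C(OC)OC)C(=O)O | intermediate
17 | (3S,5S,9S)-9-(dimethoxymethyl)-3,7-diethyl-7-hydroperoxy-5-methylundec-1-ene (both C7 epimers) | CC[C@H](C=C)C[C@H](C)CC(CC)(OO)C[C@H](CC)C(OC)OC | intermediate
18 | (4S)-4,6-diethyl-6-[(2S,4S)-4-ethyl-2-methylhex-5-en-1-yl]-3-methoxy-1,2-dioxane (C3/C6 epimer mixture) | CC[C@H](C=C)C[C@H](C)CC1(CC)C[C@H](CC)C(OC)OO1 | intermediate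
19 | trimethylsilyl acetate | CC(=O)O[Si](C)(C)C | starting material
20 | lithium 1-[(trimethylsilyl)oxy]ethen-1-olate | C=C([O-])O[Si](C)(C)C.[Li+] | intermediate
21 | 1,1-bis(trimethylsilyloxy)ethene | C=C(O[Si](C)(C)C)O[Si](C)(C)C | intermediate
22 | trimethylsilyl 2-[(3S,4S)-4,6-diethyl-6-[(2S,4S)-4-ethyl-2-methylhex-5-en-1-yl]-1,2-dioxan-3-yl]acetate (both C6 epimers) | CC[C@H](C=C)C[C@H](C)CC1(CC)C[C@H](CC)[C@H](CC(=O)O[Si](C)(C)C)OO1 | intermediate
23 | 2-[(3S,4S,6R)-4,6-diethyl-6-[(2S,4S)-4-ethyl-2-methylhex-5-en-1-yl]-1,2-dioxan-3-yl]acetic acid | CC[C@H](C=C)C[C@H](C)C[C@]1(CC)C[C@H](CC)[C@H](CC(=O)O)OO1 | intermediate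
24 | methyl vinyl ketone (but-3-en-2-one) | CC(=O)C=C | starting material
25 | 2-[(3S,4S,6R)-4,6-diethyl-6-[(2S,4S,5E)-4-ethyl-2-methyl-7-oxooct-5-en-1-yl]-1,2-dioxan-3-yl]acetic acid (CNP0329238.3) | CC[C@H](/C=C/C(C)=O)C[C@H](C)C[C@]1(CC)C[C@H](CC)[C@H](CC(=O)O)OO1 | target

## Step count and risks

Total: 12 steps. Longest linear sequence: 8 steps (1, 4, 5, 6, 8, 9, 11, 12).

**Step 9 (most likely to fail).** The peroxyl radical may dimerise to alkoxyl radicals instead of being reduced, giving tertiary alcohol and β-scission ketones. C6 is formed without control, so at best half of the material has the 6R configuration. Fallback: set out from 16 and condense it with N-hydroxypyridine-2-thione (dicyclohexylcarbodiimide, CH2Cl2, dark) to the O-acyl thiohydroxamate F1. Irradiating F1 with visible light at 0 °C in O2-saturated toluene containing tert-butyl thiol runs a thiol-mediated radical chain in which the thiol reduces the peroxyl radical. This delivers hydroperoxide 17, where the route is rejoined (acid closure to 18).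

**Step 11.** The peroxycarbenium ion may fragment or lose a proton at C4, and there is no direct precedent for the 3,4-cis preference with a C4 substituent; it rests on the axial-attack model. The C6 epimers must also be separable. Fallback: set out from 18 and open the methyl peroxyacetal with aqueous acetic acid in THF to the 1,2-dioxan-3-ol F2. Its ring-opened hydroperoxy aldehyde is olefinated with methyl (dimethoxyphosphoryl)acetate, LiCl and DBU to the hydroperoxy enoate F3. F3 closes by 6-exo oxa-Michael addition (Et2NH, CF3CH2OH) to the methyl ester F4, which is separated from its isomers by chromatography. LiOH in aqueous THF then gives 23. The cis/trans ratio at C3 in this closure is not predictable and may favour the trans isomer.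

**Step 8.** SN2 of an α-branched dianion on a β-branched iodide may be slow, with elimination or proton transfer competing. Fallback: set out from 11 and alkylate the dianion of acetic acid (LiN(iPr)2, THF/DMPU) with it to give (4R,6S)-6-ethyl-4-methyloct-7-enoic acid F5. The dianion of F5 is alkylated with bromide 5 to the α-branched acid F6. The quaternary centre is then formed last with iodoethane, the smallest and most reactive electrophile, which returns the route to 16.

Further compounds
F1 | step 9 | 2-sulfanylidenepyridin-1(2H)-yl (4S,6S)-2-[(2S)-2-(dimethoxymethyl)butyl]-2,6-diethyl-4-methyloct-7-enoate (both C2 epimers) | CC[C@H](C=C)C[C@H](C)CC(CC)(C[C@H](CC)C(OC)OC)C(=O)ON1C=CC=CC1=S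
F2 | step 11 | (4S)-4,6-diethyl-6-[(2S,4S)-4-ethyl-2-methylhex-5-en-1-yl]-1,2-dioxan-3-ol (C3/C6 epimer mixture) | CC[C@H](C=C)C[C@H](C)CC1(CC)C[C@H](CC)C(O)OO1
F3 | step 11 | methyl (2E,4S,8S,10S)-4,6,10-triethyl-6-hydroperoxy-8-methyldodeca-2,11-dienoate (both C6 epimers) | CC[C@H](C=C)C[C@H](C)CC(CC)(OO)C[C@H](CC)/C=C/C(=O)OC
F4 | step 11 | methyl 2-[(3S,4S,6R)-4,6-diethyl-6-[(2S,4S)-4-ethyl-2-methylhex-5-en-1-yl]-1,2-dioxan-3-yl]acetate | CC[C@H](C=C)C[C@H](C)C[C@]1(CC)C[C@H](CC)[C@H](CC(=O)OC)OO1
F5 | step 8 | (4R,6S)-6-ethyl-4-methyloct-7-enoic acid | CC[C@H](C=C)C[C@H](C)CCC(=O)O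
F6 | step 8 | (4S,6S)-2-[(2S)-2-(dimethoxymethyl)butyl]-6-ethyl-4-methyloct-7-enoic acid (both C2 epimers) | CC[C@H](C=C)C[C@H](C)CC(C[C@H](CC)C(OC)OC)C(=O)O
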